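Ring C is cut at the acyl–aryl bond C4–C4a and at O1–C8a, and ring A is taken back from the arene to a cyclohexadienone; the C2–O bond is kept and C2 is traced to a ketone.
On ring A the C5 hydroxyl is para to the C8 methoxy group, and C4a and C8a are the α- and β-carbons of a carbonyl placed at C5. Ring A is therefore a masked 3,4,4-trimethoxycyclohexa-2,5-dienone (a quinone monoketal), and the O1–C8a/C4–C4a pair of ring C is an oxa-Michael/Dieckmann pair on its unsubstituted enone.
Forward, ring B and the C2–C3–C4 chain are made as a β-hydroxy ester. Its alkoxide and the monoketal are joined in one operation that forms O1–C8a, closes ring C at C4–C4a and aromatises ring A by loss of methanol; this frees the 5-OH and leaves the 7- and 8-methoxy groups in place without protecting groups.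
C2 is set by asymmetric hydrogenation of the β-keto ester; its C–O bond is never broken afterwards, so the S centre is carried unchanged into the flavanone.

Key step: step 4

Step 1
Reactants: 1 2',6'-dimethoxyacetophenone
Product: 2 ethyl 3-(2,6-dimethoxyphenyl)-3-oxopropanoate
Conditions: NaH (2.2 equiv), (EtO)2CO, toluene, 110 °C; then aq. HCl
Reagents that add atoms: diethyl carbonate, CCOC(=O)OCC
Why: Crossed Claisen condensation (carbethoxylation) at the only enolisable position, the acetyl methyl group, with non-enolisable diethyl carbonate, driven forward by deprotonation of the β-keto ester product.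

Step 2
Reactants: 2 ethyl 3-(2,6-dimethoxyphenyl)-3-oxopropanoate
Product: 3 ethyl (S)-3-(2,6-dimethoxyphenyl)-3-hydroxypropanoate
Conditions: RuCl2[(R)-BINAP] (1 mol %), H2 (50 bar), EtOH, 80 °C
Reagents that add atoms: none
Why: Noyori asymmetric hydrogenation of a β-keto ester, in which ketone and ester chelate ruthenium and the (R)-BINAP ligand should direct hydrogen to the face that gives the 3S alcohol (the same spatial sense as acetoacetate to (R)-3-hydroxybutanoate, the descriptor differing only because aryl outranks CH2CO2Et), which sets the only stereocentre of the route.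

Step 3
Reactants: 4 3,4-dimethoxyphenol
Product: 5 3,4,4-trimethoxycyclohexa-2,5-dien-1-one
Conditions: PhI(OAc)2 (1.1 equiv), MeOH, 0 °C
Reagents that add atoms: methanol, CO
Why: Oxidative dearomatisation of a para-methoxyphenol with a trivalent iodine reagent, in which methanol attacks the activated phenol at the methoxy-bearing para carbon to give the quinone monoketal, a standard reaction of this phenol class.

Step 4
Reactants: 3 ethyl (S)-3-(2,6-dimethoxyphenyl)-3-hydroxypropanoate; 5 3,4,4-trimethoxycyclohexa-2,5-dien-1-one
Product: 8 (2S)-5-hydroxy-7,8,2',6'-tetramethoxyflavanone, via oxa-Michael sodium enolate 6 (not isolated), via ketal sodium diketonate 7 (not isolated)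
Conditions: NaN(SiMe3)2 (1.05 equiv), THF, –78 °C; then 5 (1.2 equiv), –78 → 0 °C; then CF3CO2H (1.5 equiv), 0 °C → rt
Reagents that add atoms: none
Why: Proposed new method: the sodium alkoxide of 3 should add to the unsubstituted enone carbon of 5 next to the ketal (oxa-Michael, O1–C8a), the enolate 6 so formed should acylate itself on the tethered ethyl ester (Dieckmann, C4–C4a) and be held as the β-diketonate 7, and the acid should then ionise the C8 ketal of 7 to an arenium ion that loses the C8a proton, so that ring A aromatises with the old dienone carbonyl as the chelated 5-OH and the ketal carbon as C8–OMe. The closest known reaction types are the base-mediated oxa-Michael/Dieckmann annulation of hydroxy esters with acrylates (to 3-oxotetrahydrofuran and 4-oxotetrahydropyran carboxylates) and the Michael/Dieckmann annulations of quinone monoketals with carbon nucleophiles (Hauser–Kraus type) that end in aromatisation by loss of methanol; the new element is an alkoxide donor on a quinone monoketal acceptor. Ring C closes in the 6-exo-trig mode at the ester carbonyl, and ring A is not closed but aromatised. No lasting stereocentre is formed, since the C8a and C4a centres of 6 and 7 become sp2, and C2 keeps the S configuration of 3 because its C–O bond is never broken and the CIP order O > aryl > CH2 > H is the same in 3 and 8. The step needs the alkoxide to add at the unsubstituted enone carbon and not at the methoxy-bearing one, which the vinylogous-ester deactivation of that carbon and the reversibility of any addition there should secure, while only the enolate carbon next to the new C–O bond can reach the ester through a six-membered transition state. It also needs conjugate addition to outrun retro-aldol cleavage and dehydration of the aldolate, for which the low temperature, the sodium counter-ion and one equivalent of base are chosen, and the diketonate 7 is too weak a base to open ring C through a C3 enolate.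

Compound list
1 | 2',6'-dimethoxyacetophenone | CC(=O)c1c(OC)cccc1OC | starting material
2 | ethyl 3-(2,6-dimethoxyphenyl)-3-oxopropanoate | CCOC(=O)CC(=O)c1c(OC)cccc1OC | intermediate
3 | ethyl (S)-3-(2,6-dimethoxyphenyl)-3-hydroxypropanoate | CCOC(=O)C[C@H](O)c1c(OC)cccc1OC | intermediate
4 | 3,4-dimethoxyphenol | COc1ccc(O)cc1OC | starting material
5 | 3,4,4-trimethoxycyclohexa-2,5-dien-1-one | COC1=CC(=O)C=CC1(OC)OC | intermediate
6 | sodium enolate of ethyl (3S)-3-(2,6-dimethoxyphenyl)-3-[(2,2,3-trimethoxy-5-oxocyclohex-3-en-1-yl)oxy]propanoate (oxa-Michael adduct, both epimers at the ring carbon) | [Na+].[O-]C1=CC(O[C@@H](CC(=O)OCC)c2c(OC)cccc2OC)C(OC)(OC)C(OC)=C1 | intermediate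
7 | (2S)-2-(2,6-dimethoxyphenyl)-5-hydroxy-7,8,8-trimethoxy-2,3,8,8a-tetrahydro-4H-chromen-4-one, sodium salt (β-diketonate, both epimers at C8a) | [Na+].COC1=CC([O-])=C2C(=O)C[C@@H](c3c(OC)cccc3OC)OC2C1(OC)OC | intermediate
8 | (2S)-5-hydroxy-7,8,2',6'-tetramethoxyflavanone | COc1cc(O)c2c(c1OC)O[C@H](c1c(OC)cccc1OC)CC2=O | target

Total step count: 4. Longest linear sequence: 3 steps (steps 1, 2 and 4); step 3 is a one-step side branch.

Steps most likely to fail

Step 4 (proposed new method). The aldolate may fragment by retro-aldol cleavage or dehydrate before it adds. The conjugate addition is reversible and may not be drained by ring closure, because both the secondary alkoxide and the enone carbon next to the ketal are hindered. The fallback uses known chemistry, sets out from 2 and returns at 8.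
- Hydrogenation of 2 with RuCl2[(S)-BINAP] would give ethyl (R)-3-(2,6-dimethoxyphenyl)-3-hydroxypropanoate F1.
- Mitsunobu etherification (PPh3, DIAD, THF, 0 °C) with commercial 3-hydroxy-4,5-dimethoxybenzaldehyde would invert C2 and give ethyl (S)-3-(2,6-dimethoxyphenyl)-3-(5-formyl-2,3-dimethoxyphenoxy)propanoate F2.
- Baeyer–Villiger oxidation (mCPBA, CH2Cl2) would turn the aldehyde into the aryl formate ethyl (S)-3-(2,6-dimethoxyphenyl)-3-[5-(formyloxy)-2,3-dimethoxyphenoxy]propanoate F3.
- LiOH in aqueous THF would cleave both esters to (S)-3-(2,6-dimethoxyphenyl)-3-(5-hydroxy-2,3-dimethoxyphenoxy)propanoic acid F4.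
- (CF3CO)2O in CH2Cl2 at 0 °C would form the mixed trifluoroacetic anhydride of F4 with O-trifluoroacetylated phenol F5. This would close the same acyl–aryl bond by intramolecular Friedel–Crafts acylation at the only free position ortho to the ether oxygen, giving (2S)-7,8,2',6'-tetramethoxy-5-(trifluoroacetoxy)flavanone F6.
- Aqueous NaHCO3 would hydrolyse the trifluoroacetate to 8.

Step 2. Hydrogenation may be slow and poorly face-selective, because the di-ortho-substituted aroyl group is twisted and crowds the ruthenium chelate. The fallback changes from asymmetric catalysis to resolution, sets out from 2 and returns at 3.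
- NaBH4 in EtOH at 0 °C would give racemic ethyl 3-(2,6-dimethoxyphenyl)-3-hydroxypropanoate F7.
- Lipase-catalysed kinetic resolution (Burkholderia cepacia lipase, vinyl acetate, t-BuOMe) should, by Kazlauskas' rule, acetylate the R enantiomer to ethyl (R)-3-acetoxy-3-(2,6-dimethoxyphenyl)propanoate F8 and leave 3, which would be separated by chromatography.

Step 3. The ketal may be hydrolysed to the quinone, or the ring oxidised further, during reaction and isolation. The fallback is electrochemical, sets out from 4 and returns at 5.
- O-Methylation (MeI, K2CO3, acetone) would give 1,2,4-trimethoxybenzene F9.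
- Anodic oxidation (Pt anode, KOH, MeOH, 0 °C) would give the quinone bisketal 1,3,3,6,6-pentamethoxycyclohexa-1,4-diene F10.
- Dilute aqueous AcOH in acetone at 0 °C would hydrolyse only the ketal whose allyl cation is stabilised by the ring methoxy group, giving 5.

Further compounds
F1 | step 4 | ethyl (R)-3-(2,6-dimethoxyphenyl)-3-hydroxypropanoate | CCOC(=O)C[C@@H](O)c1c(OC)cccc1OC
F2 | step 4 | ethyl (S)-3-(2,6-dimethoxyphenyl)-3-(5-formyl-2,3-dimethoxyphenoxy)propanoate | CCOC(=O)C[C@H](Oc1cc(C=O)cc(OC)c1OC)c1c(OC)cccc1OC
F3 | step 4 | ethyl (S)-3-(2,6-dimethoxyphenyl)-3-[5-(formyloxy)-2,3-dimethoxyphenoxy]propanoate | CCOC(=O)C[C@H](Oc1cc(OC=O)cc(OC)c1OC)c1c(OC)cccc1OC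
F4 | step 4 | (S)-3-(2,6-dimethoxyphenyl)-3-(5-hydroxy-2,3-dimethoxyphenoxy)propanoic acid | OC(=O)C[C@H](Oc1cc(O)cc(OC)c1OC)c1c(OC)cccc1OC
F5 | step 4 | mixed trifluoroacetic anhydride of F4 with O-trifluoroacetylated phenol | O=C(C[C@H](Oc1cc(OC(=O)C(F)(F)F)cc(OC)c1OC)c1c(OC)cccc1OC)OC(=O)C(F)(F)F
F6 | step 4 | (2S)-7,8,2',6'-tetramethoxy-5-(trifluoroacetoxy)flavanone | COc1cc(OC(=O)C(F)(F)F)c2c(c1OC)O[C@H](c1c(OC)cccc1OC)CC2=O
F7 | step 2 | racemic ethyl 3-(2,6-dimethoxyphenyl)-3-hydroxypropanoate | CCOC(=O)CC(O)c1c(OC)cccc1OC
F8 | step 2 | ethyl (R)-3-acetoxy-3-(2,6-dimethoxyphenyl)propanoate | CCOC(=O)C[C@@H](OC(C)=O)c1c(OC)cccc1OC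
F9 | step 3 | 1,2,4-trimethoxybenzene | COc1ccc(OC)c(OC)c1
F10 | step 3 | 1,3,3,6,6-pentamethoxycyclohexa-1,4-diene | COC1=CC(OC)(OC)C=CC1(OC)OC
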